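Lignan numbering: C7 is the carbinol carbon, C8 and C8' are the ring methines carrying C7 and the benzylic C7'H2, and C9 and C9' are the OCH2 carbons next to C8 and C8'.
Retrosynthesis: cut O–C9 of the tetrahydrofuran, tie C9' as a carbonyl to O7, cut the C7'–aryl bond, then cut C7–C8 and O7–C9' together.
Enabling feature: C7–C8 joins two adjacent stereocentres, and O7 reaches C9' along O7–C7–C8–C8'–C9', so a temporary five-membered lactone (ring L) can hold C7, C8 and C8' on one rigid ring.
Forward: acrylate and silyloxyacetaldehyde give the E allylboronate. Ring L closes in the key step, the second aryl group is added at C7', and ring L is opened reductively while the tetrahydrofuran (ring T: C8–C9–O–C9'–C8') closes.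
Stereochemistry: C7 comes from the chiral phosphoric acid (aldehyde face) and C8 from the alkene geometry through the chair (syn). C8' comes from equilibration trans to C9 on ring L, which is the cis C7/C7' relation on ring T.
The leaving group is placed on C9 rather than C9', so O7 could compete only by forming an oxetane.

Key step: step 4

Assumption: the sense of induction known for pinacol allyl- and crotylboronates (R acid, Re face of an aryl aldehyde) is taken to hold for the ester-bearing boronate. The S acid is therefore specified for Si-face attack (7S), and the R acid would be used if the sense proved reversed.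

Step 1
Reactants: 1 methyl acrylate; 2 (tert-butyldimethylsilyloxy)acetaldehyde
Product: 3 methyl 4-(tert-butyldimethylsilyloxy)-3-hydroxy-2-methylenebutanoate (racemic)
Conditions: 1 (3 equiv), quinuclidine (0.25 equiv), MeOH (0.75 equiv), neat, rt
Reagents that add atoms: none
Why: Morita–Baylis–Hillman reaction, in which the amine-derived acrylate enolate adds to the activated α-silyloxy aldehyde and the amine is then expelled; the carbinol centre is racemic and is erased in step 3.

Step 2
Reactants: 3 methyl 4-(tert-butyldimethylsilyloxy)-3-hydroxy-2-methylenebutanoate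
Product: 4 methyl 3-acetoxy-4-(tert-butyldimethylsilyloxy)-2-methylenebutanoate (racemic)
Conditions: Ac2O, pyridine, DMAP (2 mol %), CH2Cl2, 0 °C
Reagents that add atoms: acetic anhydride, CC(=O)OC(C)=O
Why: Routine O-acetylation turns the allylic hydroxyl into a leaving group, and the low temperature and small DMAP charge should suppress amine SN2' attack on the product.

Step 3
Reactants: 4 methyl 3-acetoxy-4-(tert-butyldimethylsilyloxy)-2-methylenebutanoate
Product: 5 methyl (E)-4-(tert-butyldimethylsilyloxy)-2-[(4,4,5,5-tetramethyl-1,3,2-dioxaborolan-2-yl)methyl]but-2-enoate (CH2OTBS cis to CH2B, trans to the ester)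
Conditions: B2pin2 (1.05 equiv), CuCl (10 mol %), LiCl, KOAc, DMF, rt
Reagents that add atoms: bis(pinacolato)diboron, CC1(C)OB(OC1(C)C)B1OC(C)(C)C(C)(C)O1
Why: Copper-catalysed SN2' borylation of a Morita–Baylis–Hillman acetate, in which Cu–Bpin adds to the acrylate terminus and acetate leaves; allylic strain in the elimination should place CH2OTBS trans to the ester, the geometry normally obtained from ester-derived acetates.

Step 4
Reactants: 5 methyl (E)-4-(tert-butyldimethylsilyloxy)-2-[(pinacolatoboryl)methyl]but-2-enoate; 6 3-benzyloxy-4-methoxybenzaldehyde (O-benzylisovanillin)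
Product: 8 (4S,5S)-5-(3-benzyloxy-4-methoxyphenyl)-4-[(tert-butyldimethylsilyloxy)methyl]-3-methylenedihydrofuran-2(3H)-one (aryl cis to CH2OTBS), via pinacol borate 7 (not isolated)
Conditions: (S)-3,3'-bis(2,4,6-triisopropylphenyl)-1,1'-binaphthyl-2,2'-diyl hydrogen phosphate [(S)-TRIP, 10 mol %], 4 Å MS, toluene, 0 °C, then rt until 7 is consumed
Reagents that add atoms: none
Why: Proposed new method: the phosphoric acid O–H binds a dioxaborolane oxygen of 5 while its P=O holds the formyl H of 6, which raises the Lewis acidity of boron enough for the ester-deactivated allyl unit to deliver C8 to the aldehyde carbon through a closed six-membered Zimmerman–Traxler chair, forming C7–C8 with allylic transposition and giving borate 7. The closest known reaction types are the chiral-phosphoric-acid-catalysed allyl- and crotylboration of aryl aldehydes with pinacol boronates and the thermal or acid-accelerated allylboration–lactonization of 2-alkoxycarbonyl allylboronates, and their union on an ester-bearing reagent is the untested part. Ring L closes when the boron-bound O7 of 7 adds to the ester carbonyl C9' and methoxide passes to boron, a 5-exo-trig acyl substitution assisted by the same mild acid. C7 (S) is controlled by the catalyst, whose triisopropylphenyl walls should leave only the Si face of the bound aldehyde open, and C8 (S) is controlled by the chair, in which the aryl group is equatorial and CH2OTBS, cis to CH2B on the E alkene, is axial, so the syn adduct and hence the cis lactone should result. The step needs γ-regioselectivity, syn diastereoselectivity and a catalysed pathway that outruns the background: the first two follow from the cyclic boron-to-oxygen transfer and the single alkene geometry of 5, the third from the very slow uncatalysed reaction of this electron-poor boronate with an electron-rich aldehyde at or below room temperature. A weak acid is essential, because a strong one would ionize the 4-methoxybenzylic C7–O bond of 8 and leak to the trans lactone.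

Step 5
Reactants: 8 cis α-methylene lactone; 9 (3-benzyloxy-4-methoxyphenyl)boronic acid
Product: 10 (3S,4S,5S)-3-(3-benzyloxy-4-methoxybenzyl)-5-(3-benzyloxy-4-methoxyphenyl)-4-[(tert-butyldimethylsilyloxy)methyl]dihydrofuran-2(3H)-one (all-cis C8' epimer expected to dominate; any 11 formed alongside is carried on)
Conditions: 9 (1.8 equiv), [Rh(cod)OH]2 (2.5 mol %), 1,4-dioxane/H2O 10:1, 50 °C
Reagents that add atoms: none
Why: Rhodium-catalysed 1,4-addition of an arylboronic acid (Hayashi–Miyaura type) to a 1,1-disubstituted acceptor, in which aryl-rhodium adds to the unhindered exocyclic CH2 and water protonates the oxa-π-allyl enolate from the face opposite the two cis substituents; the C8' centre set here is provisional and is corrected in step 6.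

Step 6
Reactants: 10 all-cis lactone (with any 11)
Product: 11 (3R,4S,5S)-3-(3-benzyloxy-4-methoxybenzyl)-5-(3-benzyloxy-4-methoxyphenyl)-4-[(tert-butyldimethylsilyloxy)methyl]dihydrofuran-2(3H)-one (benzyl trans to CH2OTBS, aryl cis to CH2OTBS)
Conditions: DBU (1 equiv), toluene, 80 °C
Reagents that add atoms: none
Why: Base-mediated α-epimerization under thermodynamic control, in which reversible enolization at C8' (the only acidic C–H) relieves the all-cis crowding and should settle the benzyl group trans to CH2OTBS (8'R); C8 carries no leaving group, so E1cB loss is not available.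

Step 7
Reactants: 11 (3R,4S,5S)-silyl ether lactone
Product: 12 (3R,4S,5S)-3-(3-benzyloxy-4-methoxybenzyl)-5-(3-benzyloxy-4-methoxyphenyl)-4-(hydroxymethyl)dihydrofuran-2(3H)-one
Conditions: Et3N·3HF, THF, rt; crude alcohol used at once
Reagents that add atoms: none
Why: Fluoride cleavage of a primary TBS ether under nearly neutral conditions should spare the acid-labile benzylic C7–O bond and keep the acyl shift from O7 to O9 slow.

Step 8
Reactants: 12 hydroxymethyl lactone
Product: 13 [(2S,3S,4R)-4-(3-benzyloxy-4-methoxybenzyl)-2-(3-benzyloxy-4-methoxyphenyl)-5-oxotetrahydrofuran-3-yl]methyl methanesulfonate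
Conditions: MsCl, Et3N, CH2Cl2, −10 °C
Reagents that add atoms: methanesulfonyl chloride, CS(=O)(=O)Cl
Why: Fast sulfene-type mesylation of the only free (primary) hydroxyl installs the leaving group on C9 while O7 is still locked in ring L.

Step 9
Reactants: 13 lactone mesylate
Product: 15 (S)-(3-benzyloxy-4-methoxyphenyl)[(3S,4R)-4-(3-benzyloxy-4-methoxybenzyl)tetrahydrofuran-3-yl]methanol, via diol mesylate 14 (not isolated)
Conditions: LiBH4, THF, 0 °C to rt; then MeOH, K2CO3, rt to 40 °C
Reagents that add atoms: none
Why: Lactone reduction followed by intramolecular Williamson etherification, in which the freed primary O9' displaces the C9 mesylate (5-exo-tet) while O7 could only close an oxetane (4-exo-tet), so the 7,9'-epoxy isomer is excluded; no stereocentre is touched, and the trans C9/C7' relation of ring L becomes the cis C7/C7' relation of ring T.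

Step 10
Reactants: 15 bis(benzyl ether) of the target
Product: 16 (S)-(3-hydroxy-4-methoxyphenyl)[(3S,4R)-4-(3-hydroxy-4-methoxybenzyl)tetrahydrofuran-3-yl]methanol (CNP0108210.1)
Conditions: H2 (1 atm), Pd/C (10 wt %), NaHCO3 (0.1 equiv), EtOAc/EtOH 1:1, rt, stopped after uptake of 2 equiv H2
Reagents that add atoms: none
Why: Catalytic hydrogenolysis cleaves aryl benzyl ethers much faster than a secondary benzylic alcohol when the medium is kept free of acid, so C7–OH and its configuration should persist.

Compound list
1 | methyl acrylate | C=CC(=O)OC | starting material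
2 | (tert-butyldimethylsilyloxy)acetaldehyde | O=CCO[Si](C)(C)C(C)(C)C | starting material
3 | methyl 4-(tert-butyldimethylsilyloxy)-3-hydroxy-2-methylenebutanoate (racemic) | C=C(C(=O)OC)C(O)CO[Si](C)(C)C(C)(C)C | intermediate
4 | methyl 3-acetoxy-4-(tert-butyldimethylsilyloxy)-2-methylenebutanoate (racemic) | C=C(C(=O)OC)C(OC(C)=O)CO[Si](C)(C)C(C)(C)C | intermediate
5 | methyl (E)-4-(tert-butyldimethylsilyloxy)-2-[(4,4,5,5-tetramethyl-1,3,2-dioxaborolan-2-yl)methyl]but-2-enoate | COC(=O)/C(CB1OC(C)(C)C(C)(C)O1)=C/CO[Si](C)(C)C(C)(C)C | intermediate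
6 | 3-benzyloxy-4-methoxybenzaldehyde | COc1ccc(C=O)cc1OCc1ccccc1 | starting material
7 | methyl (3S)-3-[(S)-(3-benzyloxy-4-methoxyphenyl)(pinacolatoboryloxy)methyl]-4-(tert-butyldimethylsilyloxy)-2-methylenebutanoate | COC(=O)C(=C)[C@@H](CO[Si](C)(C)C(C)(C)C)[C@H](OB1OC(C)(C)C(C)(C)O1)c1ccc(OC)c(OCc2ccccc2)c1 | intermediate
8 | (4S,5S)-5-(3-benzyloxy-4-methoxyphenyl)-4-[(tert-butyldimethylsilyloxy)methyl]-3-methylenedihydrofuran-2(3H)-one | O=C1C(=C)[C@@H](CO[Si](C)(C)C(C)(C)C)[C@@H](c2ccc(OC)c(OCc3ccccc3)c2)O1 | intermediate
9 | (3-benzyloxy-4-methoxyphenyl)boronic acid | COc1ccc(B(O)O)cc1OCc1ccccc1 | starting material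
10 | (3S,4S,5S)-3-(3-benzyloxy-4-methoxybenzyl)-5-(3-benzyloxy-4-methoxyphenyl)-4-[(tert-butyldimethylsilyloxy)methyl]dihydrofuran-2(3H)-one | O=C1[C@@H](Cc2ccc(OC)c(OCc3ccccc3)c2)[C@@H](CO[Si](C)(C)C(C)(C)C)[C@@H](c2ccc(OC)c(OCc3ccccc3)c2)O1 | intermediate
11 | (3R,4S,5S)-3-(3-benzyloxy-4-methoxybenzyl)-5-(3-benzyloxy-4-methoxyphenyl)-4-[(tert-butyldimethylsilyloxy)methyl]dihydrofuran-2(3H)-one | O=C1[C@H](Cc2ccc(OC)c(OCc3ccccc3)c2)[C@@H](CO[Si](C)(C)C(C)(C)C)[C@@H](c2ccc(OC)c(OCc3ccccc3)c2)O1 | intermediate
12 | (3R,4S,5S)-3-(3-benzyloxy-4-methoxybenzyl)-5-(3-benzyloxy-4-methoxyphenyl)-4-(hydroxymethyl)dihydrofuran-2(3H)-one | O=C1[C@H](Cc2ccc(OC)c(OCc3ccccc3)c2)[C@@H](CO)[C@@H](c2ccc(OC)c(OCc3ccccc3)c2)O1 | intermediate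
13 | [(2S,3S,4R)-4-(3-benzyloxy-4-methoxybenzyl)-2-(3-benzyloxy-4-methoxyphenyl)-5-oxotetrahydrofuran-3-yl]methyl methanesulfonate | O=C1[C@H](Cc2ccc(OC)c(OCc3ccccc3)c2)[C@@H](COS(C)(=O)=O)[C@@H](c2ccc(OC)c(OCc3ccccc3)c2)O1 | intermediate
14 | (2S,3R)-3-(3-benzyloxy-4-methoxybenzyl)-2-[(S)-(3-benzyloxy-4-methoxyphenyl)(hydroxy)methyl]-4-hydroxybutyl methanesulfonate | OC[C@H](Cc1ccc(OC)c(OCc2ccccc2)c1)[C@@H](COS(C)(=O)=O)[C@@H](c1ccc(OC)c(OCc2ccccc2)c1)O | intermediate
15 | (S)-(3-benzyloxy-4-methoxyphenyl)[(3S,4R)-4-(3-benzyloxy-4-methoxybenzyl)tetrahydrofuran-3-yl]methanol | COc1ccc(C[C@H]2COC[C@H]2[C@H](O)c2ccc(OC)c(OCc3ccccc3)c2)cc1OCc1ccccc1 | intermediate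
16 | (S)-(3-hydroxy-4-methoxyphenyl)[(3S,4R)-4-(3-hydroxy-4-methoxybenzyl)tetrahydrofuran-3-yl]methanol | COc1ccc(C[C@H]2COC[C@H]2[C@H](O)c2ccc(OC)c(O)c2)cc1O | target

Total steps: 10. Longest linear sequence: 10 steps (from 1 or 2 to 16).

Steps most likely to fail

Step 4. The weak acid may accelerate the electron-poor boronate too little. Conversion would then stall, or the temperature needed would let the uncatalysed pathway erode the facial selectivity. Slow closure of ring L or acid-induced loss of the cis relation are further concerns. The fallback sets out from 5 and 6 and gives up catalyst control. The uncatalysed thermal allylboration–lactonization (toluene, 80–110 °C) is a known reaction that keeps the chair-derived cis selectivity, and it should give the racemate, that is 8 together with the mirror-image (4R,5R)-lactone F1. Preparative chromatography on a chiral stationary phase then delivers 8, where the route is rejoined.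

Step 5. The aryl-rhodium adduct may undergo β-hydride elimination towards the benzylidene lactone. The electron-rich boronic acid may protodeboronate, or the exocyclic double bond may migrate into the ring and erase C8. The fallback sets out from 8 and replaces catalytic boron-to-rhodium transfer by a stoichiometric organocopper addition. Purchased 2-(benzyloxy)-4-bromo-1-methoxybenzene F2 is converted with Mg in THF into (3-benzyloxy-4-methoxyphenyl)magnesium bromide F3. This is added to 8 in the presence of CuBr·SMe2 (THF, −40 °C). An NH4Cl quench protonates the enolate and gives the C8' epimer mixture, which rejoins the route at 10 for the equilibration of step 6.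

Step 7. Once the C9 hydroxyl is free, the acyl group may migrate from O7 to O9 through the bridged tetrahedral intermediate, which would open ring L too early and expose O7. The fallback sets out from 11 and never releases the alcohol. The known DBU-catalysed interconversion of a silyl ether with p-toluenesulfonyl fluoride (MeCN, rt) should give the lactone C9 tosylate F4 directly. Treatment as in step 9 (LiBH4, THF; then K2CO3, MeOH) passes through the diol tosylate F5 and comes back to the route at 15.

Further compounds
F1 | step 4 | (4R,5R)-5-(3-benzyloxy-4-methoxyphenyl)-4-[(tert-butyldimethylsilyloxy)methyl]-3-methylenedihydrofuran-2(3H)-one | O=C1C(=C)[C@H](CO[Si](C)(C)C(C)(C)C)[C@H](c2ccc(OC)c(OCc3ccccc3)c2)O1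
F2 | step 5 | 2-(benzyloxy)-4-bromo-1-methoxybenzene | COc1ccc(Br)cc1OCc1ccccc1
F3 | step 5 | (3-benzyloxy-4-methoxyphenyl)magnesium bromide | COc1ccc([Mg]Br)cc1OCc1ccccc1
F4 | step 7 | [(2S,3S,4R)-4-(3-benzyloxy-4-methoxybenzyl)-2-(3-benzyloxy-4-methoxyphenyl)-5-oxotetrahydrofuran-3-yl]methyl 4-methylbenzenesulfonate | O=C1[C@H](Cc2ccc(OC)c(OCc3ccccc3)c2)[C@@H](COS(=O)(=O)c2ccc(C)cc2)[C@@H](c2ccc(OC)c(OCc3ccccc3)c2)O1
F5 | step 7 | (2S,3R)-3-(3-benzyloxy-4-methoxybenzyl)-2-[(S)-(3-benzyloxy-4-methoxyphenyl)(hydroxy)methyl]-4-hydroxybutyl 4-methylbenzenesulfonate | OC[C@H](Cc1ccc(OC)c(OCc2ccccc2)c1)[C@@H](COS(=O)(=O)c1ccc(C)cc1)[C@@H](c1ccc(OC)c(OCc2ccccc2)c1)O
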